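**Strategy**

The dihydrofuran ring (ring C) is disconnected at O1–C2, which leads back to an open (S)-2,3-diarylpropan-1-ol whose single stereocentre, the future C3, is set by an Evans alkylation. The key step exploits that C2 is the benzylic carbon para to the free hydroxyl of the guaiacyl ring (ring B): Ag2O converts it into the exocyclic carbon of a p-quinone methide, and fluoride then unmasks the ring-A phenoxide, which adds to C2, forming O1–C2, ring C and the C2 stereocentre trans to C3 in one operation. The precursor carries a free ring-B phenol, silyl ethers on the ring-A oxygen and the side-chain alcohol, and a free C3 hydroxymethyl group for the later esterification.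

Key step: step 10

**Remarks on the chemistry (assumptions and design choices)**

- Ring A is the benzo ring of the benzofuran (OMe at C7, side chain at C5), ring B the guaiacyl ring on C2, ring C the dihydrofuran ring. TBS = tert-butyldimethylsilyl; "TBS-oxy" = OSi(CH3)2C(CH3)3.
- Assumption: compounds 1, 8, 11 and 20 are purchased; 11 is the O-benzyl ether of vanillyl alcohol.
- The stereocentre of the open precursor is (S); a trans closure then gives (2R,3S), as in the target.
- The C3 hydroxymethyl group is left unprotected in the precursor. It can reach the quinone methide carbon only through a four-membered ring, so it should not compete. Leaving it free removes any later need to tell two primary silyl ethers apart and makes the key-step product ready for esterification.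
- Both silyl ethers are TBS groups put on in one operation. The key step distinguishes them because fluoride cleaves the aryl silyl ether much faster than the primary alkyl one.
- The acetic acid arm of ring A is introduced by an aromatic Claisen rearrangement, so its position ortho to the phenolic oxygen does not depend on the regioselectivity of a halogenation.
- Quinone methide 17 may form as either geometric isomer of its exocyclic double bond; both lead to the same product.

**Route**

Step 1
Reactants: 1 dihydroconiferyl alcohol [4-(3-hydroxypropyl)-2-methoxyphenol]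
Product: 2 3-[3-methoxy-4-(prop-2-en-1-yloxy)phenyl]propan-1-ol
Conditions: allyl bromide (1.2 equiv), K2CO3 (1.5 equiv), acetone, reflux
Reagents that add atoms: allyl bromide, C=CCBr
Why: Williamson ether synthesis in which K2CO3 ionises only the phenol, so the allyl group goes on the phenolic oxygen and the aliphatic alcohol is left free.

Step 2
Reactants: 2 3-[3-methoxy-4-(prop-2-en-1-yloxy)phenyl]propan-1-ol
Product: 3 4-(3-hydroxypropyl)-2-methoxy-6-(prop-2-en-1-yl)phenol
Conditions: N,N-diethylaniline, 200 °C, Ar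
Reagents that add atoms: none
Why: Aromatic Claisen rearrangement ([3,3]-sigmatropic shift followed by tautomerisation) that can deliver the allyl group only to C6, because the other ortho position carries the methoxy group and the para position carries the side chain.

Step 3
Reactants: 3 4-(3-hydroxypropyl)-2-methoxy-6-(prop-2-en-1-yl)phenol
Product: 4 1-(TBS-oxy)-2-methoxy-4-[3-(TBS-oxy)propyl]-6-(prop-2-en-1-yl)benzene
Conditions: TBSCl (2.5 equiv), imidazole (5 equiv), DMF, rt → 40 °C
Reagents that add atoms: tert-butyldimethylsilyl chloride (TBSCl), CC(C)(C)[Si](C)(C)Cl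
Why: Standard silylation with TBSCl and imidazole protects the phenol and the primary alcohol in one operation, the aryl silyl ether later shielding ring A from oxidation and serving as the latent phenoxide.

Step 4
Reactants: 4 1-(TBS-oxy)-2-methoxy-4-[3-(TBS-oxy)propyl]-6-(prop-2-en-1-yl)benzene
Product: 7 {2-(TBS-oxy)-3-methoxy-5-[3-(TBS-oxy)propyl]phenyl}acetic acid, via ozonide 5 (not isolated), via aldehyde 6 (not isolated)
Conditions: O3, CH2Cl2, −78 °C (indicator end point); PPh3, −78 °C → rt; solvent switch; NaClO2, NaH2PO4, 2-methyl-2-butene, t-BuOH/H2O, 0 °C → rt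
Reagents that add atoms: ozone, [O-][O+]=O; sodium chlorite, [Na+].[O-]Cl=O
Why: Ozonolysis with reductive work-up followed by Pinnick oxidation of the crude arylacetaldehyde, the terminal alkene consuming ozone far faster than the arene at −78 °C and the chlorite oxidation (with 2-methyl-2-butene as hypochlorite scavenger) touching only the aldehyde.

Step 5
Reactants: 7 {2-(TBS-oxy)-3-methoxy-5-[3-(TBS-oxy)propyl]phenyl}acetic acid; 8 (4S)-4-benzyl-1,3-oxazolidin-2-one
Product: 10 (4S)-4-benzyl-3-({2-(TBS-oxy)-3-methoxy-5-[3-(TBS-oxy)propyl]phenyl}acetyl)-1,3-oxazolidin-2-one, via mixed pivalic anhydride 9 (not isolated)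
Conditions: t-BuCOCl, Et3N, THF, −20 °C; then 8, LiCl, −20 °C → rt
Reagents that add atoms: none
Why: N-acylation of the oxazolidinone through the mixed pivalic anhydride under LiCl/Et3N activation, attack occurring at the unhindered arylacetyl carbonyl and not at the tert-butyl-shielded one.

Step 6
Reactants: 11 [4-(benzyloxy)-3-methoxyphenyl]methanol
Product: 12 1-(benzyloxy)-4-(bromomethyl)-2-methoxybenzene
Conditions: PBr3 (0.4 equiv), Et2O, 0 °C; used directly
Reagents that add atoms: phosphorus tribromide, BrP(Br)Br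
Why: Conversion of a primary benzylic alcohol into its bromide with PBr3 by substitution of the intermediate phosphite ester, the labile electron-rich bromide being used without storage.

Step 7
Reactants: 10 (4S)-4-benzyl-3-({2-(TBS-oxy)-3-methoxy-5-[3-(TBS-oxy)propyl]phenyl}acetyl)-1,3-oxazolidin-2-one; 12 1-(benzyloxy)-4-(bromomethyl)-2-methoxybenzene
Product: 14 (4S)-4-benzyl-3-[(2S)-3-[4-(benzyloxy)-3-methoxyphenyl]-2-{2-(TBS-oxy)-3-methoxy-5-[3-(TBS-oxy)propyl]phenyl}propanoyl]-1,3-oxazolidin-2-one, via sodium enolate 13 (not isolated)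
Conditions: NaN(SiMe3)2 (1.05 equiv), THF, −78 °C; then 12 (1.5 equiv), −78 → −40 °C; AcOH quench at −78 °C
Reagents that add atoms: none
Why: Evans asymmetric alkylation in which the sodium-chelated Z-enolate is attacked by the benzylic bromide on the face away from the C4 benzyl group of the auxiliary, which sets the (S) centre (future C3), and a cold acidic quench keeps the acidic α-aryl position from epimerising.

Step 8
Reactants: 14 (4S)-4-benzyl-3-[(2S)-3-[4-(benzyloxy)-3-methoxyphenyl]-2-{2-(TBS-oxy)-3-methoxy-5-[3-(TBS-oxy)propyl]phenyl}propanoyl]-1,3-oxazolidin-2-one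
Product: 15 (2S)-3-[4-(benzyloxy)-3-methoxyphenyl]-2-{2-(TBS-oxy)-3-methoxy-5-[3-(TBS-oxy)propyl]phenyl}propan-1-ol
Conditions: LiBH4, H2O (1 equiv), Et2O/THF, 0 °C
Reagents that add atoms: none
Why: Reductive cleavage of the N-acyl oxazolidinone with LiBH4, hydride attacking the exocyclic carbonyl to release the primary alcohol and the recoverable auxiliary without affecting the stereocentre or the silyl ethers.

Step 9
Reactants: 15 (2S)-3-[4-(benzyloxy)-3-methoxyphenyl]-2-{2-(TBS-oxy)-3-methoxy-5-[3-(TBS-oxy)propyl]phenyl}propan-1-ol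
Product: 16 4-[(2S)-3-hydroxy-2-{2-(TBS-oxy)-3-methoxy-5-[3-(TBS-oxy)propyl]phenyl}propyl]-2-methoxyphenol
Conditions: H2 (1 atm), Pd/C (10 wt% palladium on carbon), EtOAc, rt
Reagents that add atoms: none
Why: Hydrogenolysis of the benzyl aryl ether over palladium on carbon, which in EtOAc leaves both silyl ethers intact and finds no other reducible group, so that only the ring-B phenol is unmasked.

Step 10
Reactants: 16 4-[(2S)-3-hydroxy-2-{2-(TBS-oxy)-3-methoxy-5-[3-(TBS-oxy)propyl]phenyl}propyl]-2-methoxyphenol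
Product: 19 4-[(2R,3S)-3-(hydroxymethyl)-7-methoxy-5-[3-(TBS-oxy)propyl]-2,3-dihydro-1-benzofuran-2-yl]-2-methoxyphenol, via quinone methide 17 (not isolated), via quinone methide phenoxide 18 (not isolated)
Conditions: Ag2O (3 equiv), CH2Cl2 (0.02 M), rt, dark; filtration through Celite under Ar; then Bu4NF (1.05 equiv, THF), −78 → 0 °C; AcOH (1.1 equiv)
Reagents that add atoms: none
Why: Oxidation of the 4-alkyl-2-methoxyphenol of ring B on Ag2O (two one-electron steps and loss of the C2 hydrogen) should give p-quinone methide 17 with C2 as its exocyclic electrophilic carbon, and after removal of the silver one equivalent of fluoride cleaves the aryl silyl ether of ring A so that phenoxide 18 adds 1,6 to C2, which re-aromatises ring B and forms O1–C2. The closest known reaction types are the Ag2O oxidation of 4-alkylguaiacols to p-quinone methides and the intramolecular addition of a phenol or phenoxide to a quinone methide that closes the phenylcoumaran ring in oxidative phenol coupling. Ring C is closed in a 5-exo-trig mode, since the attacked C2=C1' double bond lies outside the new ring. The new C2 stereocentre is controlled by the existing C3 centre: the aryl group takes the face opposite to the C3 hydroxymethyl group in the envelope transition state, and because the addition is reversible for a para-hydroxyaryl benzylic ether the more stable trans (2R,3S) isomer should accumulate. The step needs oxidation of ring B only (secured by the silyl ether on the ring-A oxygen), a single site of quinone methide formation (C2 is the only benzylic carbon para to a free phenol) and cleavage of the aryl silyl ether in preference to the primary alkyl one (secured by the better phenoxide leaving group, one equivalent of fluoride and low temperature). The free primary alcohol should not interfere because its addition to C2 would give a four-membered ring.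

Step 11
Reactants: 19 4-[(2R,3S)-3-(hydroxymethyl)-7-methoxy-5-[3-(TBS-oxy)propyl]-2,3-dihydro-1-benzofuran-2-yl]-2-methoxyphenol; 20 (E)-p-coumaric acid
Product: 21 {(2R,3S)-2-(4-hydroxy-3-methoxyphenyl)-7-methoxy-5-[3-(TBS-oxy)propyl]-2,3-dihydro-1-benzofuran-3-yl}methyl (2E)-3-(4-hydroxyphenyl)prop-2-enoate
Conditions: 20 (1.2 equiv), PPh3 (1.3 equiv), diisopropyl azodicarboxylate (1.3 equiv), THF, 0 °C → rt
Reagents that add atoms: none
Why: Mitsunobu esterification in which the primary alcohol is activated as an alkoxyphosphonium ion and displaced by the carboxylate, the only pronucleophile acidic enough to react efficiently, so that both phenols can stay free, and no stereocentre is touched because substitution takes place at the CH2 group.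

Step 12
Reactants: 21 {(2R,3S)-2-(4-hydroxy-3-methoxyphenyl)-7-methoxy-5-[3-(TBS-oxy)propyl]-2,3-dihydro-1-benzofuran-3-yl}methyl (2E)-3-(4-hydroxyphenyl)prop-2-enoate
Product: 22 {(2R,3S)-2-(4-hydroxy-3-methoxyphenyl)-5-(3-hydroxypropyl)-7-methoxy-2,3-dihydro-1-benzofuran-3-yl}methyl (2E)-3-(4-hydroxyphenyl)prop-2-enoate (CNP0202924.1)
Conditions: HF·pyridine, pyridine, THF, 0 °C → rt
Reagents that add atoms: none
Why: Fluoride-mediated cleavage of the primary silyl ether under buffered non-basic conditions, which the cinnamate ester, the phenols, the benzylic C2–O1 bond and both stereocentres should tolerate.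

**Compound list**

1 | dihydroconiferyl alcohol, 4-(3-hydroxypropyl)-2-methoxyphenol | COc1cc(CCCO)ccc1O | starting material
2 | 3-[3-methoxy-4-(prop-2-en-1-yloxy)phenyl]propan-1-ol | COc1cc(CCCO)ccc1OCC=C | intermediate
3 | 4-(3-hydroxypropyl)-2-methoxy-6-(prop-2-en-1-yl)phenol | COc1cc(CCCO)cc(CC=C)c1O | intermediate
4 | 1-(TBS-oxy)-2-methoxy-4-[3-(TBS-oxy)propyl]-6-(prop-2-en-1-yl)benzene | COc1cc(CCCO[Si](C)(C)C(C)(C)C)cc(CC=C)c1O[Si](C)(C)C(C)(C)C | intermediate
5 | 3-{2-(TBS-oxy)-3-methoxy-5-[3-(TBS-oxy)propyl]benzyl}-1,2,4-trioxolane (secondary ozonide of 4) | COc1cc(CCCO[Si](C)(C)C(C)(C)C)cc(CC2OCOO2)c1O[Si](C)(C)C(C)(C)C | intermediate (not isolated)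
6 | {2-(TBS-oxy)-3-methoxy-5-[3-(TBS-oxy)propyl]phenyl}acetaldehyde | COc1cc(CCCO[Si](C)(C)C(C)(C)C)cc(CC=O)c1O[Si](C)(C)C(C)(C)C | intermediate (not isolated)
7 | {2-(TBS-oxy)-3-methoxy-5-[3-(TBS-oxy)propyl]phenyl}acetic acid | COc1cc(CCCO[Si](C)(C)C(C)(C)C)cc(CC(=O)O)c1O[Si](C)(C)C(C)(C)C | intermediate
8 | (4S)-4-benzyl-1,3-oxazolidin-2-one | O=C1N[C@@H](Cc2ccccc2)CO1 | starting material
9 | mixed anhydride of acid 7 with pivalic acid | COc1cc(CCCO[Si](C)(C)C(C)(C)C)cc(CC(=O)OC(=O)C(C)(C)C)c1O[Si](C)(C)C(C)(C)C | intermediate (not isolated)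
10 | (4S)-4-benzyl-3-({2-(TBS-oxy)-3-methoxy-5-[3-(TBS-oxy)propyl]phenyl}acetyl)-1,3-oxazolidin-2-one | COc1cc(CCCO[Si](C)(C)C(C)(C)C)cc(CC(=O)N2[C@@H](Cc3ccccc3)COC2=O)c1O[Si](C)(C)C(C)(C)C | intermediate
11 | [4-(benzyloxy)-3-methoxyphenyl]methanol | COc1cc(CO)ccc1OCc1ccccc1 | starting material
12 | 1-(benzyloxy)-4-(bromomethyl)-2-methoxybenzene | COc1cc(CBr)ccc1OCc1ccccc1 | intermediate
13 | sodium (Z)-enolate of imide 10 | COc1cc(CCCO[Si](C)(C)C(C)(C)C)cc(/C=C(\[O-])N2[C@@H](Cc3ccccc3)COC2=O)c1O[Si](C)(C)C(C)(C)C.[Na+] | intermediate (not isolated)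
14 | (4S)-4-benzyl-3-[(2S)-3-[4-(benzyloxy)-3-methoxyphenyl]-2-{2-(TBS-oxy)-3-methoxy-5-[3-(TBS-oxy)propyl]phenyl}propanoyl]-1,3-oxazolidin-2-one | COc1cc(C[C@H](C(=O)N2[C@@H](Cc3ccccc3)COC2=O)c2cc(CCCO[Si](C)(C)C(C)(C)C)cc(OC)c2O[Si](C)(C)C(C)(C)C)ccc1OCc1ccccc1 | intermediate
15 | (2S)-3-[4-(benzyloxy)-3-methoxyphenyl]-2-{2-(TBS-oxy)-3-methoxy-5-[3-(TBS-oxy)propyl]phenyl}propan-1-ol | COc1cc(C[C@H](CO)c2cc(CCCO[Si](C)(C)C(C)(C)C)cc(OC)c2O[Si](C)(C)C(C)(C)C)ccc1OCc1ccccc1 | intermediate
16 | 4-[(2S)-3-hydroxy-2-{2-(TBS-oxy)-3-methoxy-5-[3-(TBS-oxy)propyl]phenyl}propyl]-2-methoxyphenol (key-step precursor) | COc1cc(C[C@H](CO)c2cc(CCCO[Si](C)(C)C(C)(C)C)cc(OC)c2O[Si](C)(C)C(C)(C)C)ccc1O | intermediate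
17 | 4-[(2S)-3-hydroxy-2-{2-(TBS-oxy)-3-methoxy-5-[3-(TBS-oxy)propyl]phenyl}propylidene]-2-methoxycyclohexa-2,5-dien-1-one (p-quinone methide) | COC1=CC(=C[C@H](CO)c2cc(CCCO[Si](C)(C)C(C)(C)C)cc(OC)c2O[Si](C)(C)C(C)(C)C)C=CC1=O | intermediate (not isolated)
18 | tetrabutylammonium 2-[(2S)-1-hydroxy-3-(3-methoxy-4-oxocyclohexa-2,5-dien-1-ylidene)propan-2-yl]-6-methoxy-4-[3-(TBS-oxy)propyl]phenolate | COC1=CC(=C[C@H](CO)c2cc(CCCO[Si](C)(C)C(C)(C)C)cc(OC)c2[O-])C=CC1=O.CCCC[N+](CCCC)(CCCC)CCCC | intermediate (not isolated)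
19 | 4-[(2R,3S)-3-(hydroxymethyl)-7-methoxy-5-[3-(TBS-oxy)propyl]-2,3-dihydro-1-benzofuran-2-yl]-2-methoxyphenol (key-step product, trans) | COc1cc([C@@H]2Oc3c(OC)cc(CCCO[Si](C)(C)C(C)(C)C)cc3[C@H]2CO)ccc1O | intermediate
20 | (E)-p-coumaric acid | OC(=O)/C=C/c1ccc(O)cc1 | starting material
21 | {(2R,3S)-2-(4-hydroxy-3-methoxyphenyl)-7-methoxy-5-[3-(TBS-oxy)propyl]-2,3-dihydro-1-benzofuran-3-yl}methyl (2E)-3-(4-hydroxyphenyl)prop-2-enoate | COc1cc([C@@H]2Oc3c(OC)cc(CCCO[Si](C)(C)C(C)(C)C)cc3[C@H]2COC(=O)/C=C/c2ccc(O)cc2)ccc1O | intermediate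
22 | {(2R,3S)-2-(4-hydroxy-3-methoxyphenyl)-5-(3-hydroxypropyl)-7-methoxy-2,3-dihydro-1-benzofuran-3-yl}methyl (2E)-3-(4-hydroxyphenyl)prop-2-enoate | COc1cc([C@@H]2Oc3c(OC)cc(CCCO)cc3[C@H]2COC(=O)/C=C/c2ccc(O)cc2)ccc1O | target

**Step count and risks**

Total step count: 12. Longest linear sequence: 11 steps (1 → 22 through steps 1–5 and 7–12; step 6 is a one-step side branch).

Steps most likely to fail:

1. Step 10 (key step). Under the basic fluoride the quinone methide may lose the C3 proton and tautomerise to the stilbene, or add to a second molecule, before the hindered aryl silyl ether is cleaved and the ring closes; the fluoride may also start to attack the primary silyl ether. Fallback: separate the oxidation from the ring closure and close under acid instead of base. Setting out from 16, oxidation with 2,3-dichloro-5,6-dicyano-1,4-benzoquinone in CH2Cl2/MeOH at 0 °C should trap the quinone methide at once as the benzylic methyl ether 4-[(2S)-3-hydroxy-1-methoxy-2-{2-(TBS-oxy)-3-methoxy-5-[3-(TBS-oxy)propyl]phenyl}propyl]-2-methoxyphenol F1 (both C1 epimers). Bu4NF (1.05 equiv, THF, −40 → 0 °C, AcOH quench) should then free the ring-A phenol to give 2-[(2S)-3-hydroxy-1-(4-hydroxy-3-methoxyphenyl)-1-methoxypropan-2-yl]-6-methoxy-4-[3-(TBS-oxy)propyl]phenol F2. Catalytic p-toluenesulfonic acid in CH2Cl2 at −20 °C should ionise the p-hydroxybenzyl ether and let the phenol capture the cation trans to the C3 substituent, which gives compound 19, where the route is rejoined.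

2. Step 7. The hindered, aryl-stabilised enolate may alkylate slowly, the ortho aryl silyl group may migrate to the enolate, or residual base may epimerise the acidic α-aryl centre, all of which erode diastereomeric purity. Fallback: set the centre by catalytic asymmetric hydrogenation instead of enolate alkylation. Setting out from acid 7, Perkin condensation with commercial 4-(benzyloxy)-3-methoxybenzaldehyde (Ac2O, Et3N, 100 °C, aqueous work-up) should give (2E)-3-[4-(benzyloxy)-3-methoxyphenyl]-2-{2-(TBS-oxy)-3-methoxy-5-[3-(TBS-oxy)propyl]phenyl}prop-2-enoic acid F3. Hydrogenation with Ru(OAc)2(BINAP) (H2, MeOH; the BINAP enantiomer that a test run shows to give the S acid) should give (2S)-3-[4-(benzyloxy)-3-methoxyphenyl]-2-{2-(TBS-oxy)-3-methoxy-5-[3-(TBS-oxy)propyl]phenyl}propanoic acid F4, upgraded if necessary by crystallising a salt with a chiral amine. Reduction with BH3·SMe2 in THF should give alcohol 15, where the route is rejoined.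

3. Step 11. Chemoselectivity may be lost through O-alkylation of a phenol by the alkoxyphosphonium ion, or elimination may compete with substitution at the β-branched carbinol. Fallback: mask the phenols and acylate the alcohol instead of alkylating the carboxylate. Setting out from 19, phenol-selective allylation (allyl bromide, K2CO3, DMF, rt, as in step 1) should give 4-[(2R,3S)-3-(hydroxymethyl)-7-methoxy-5-[3-(TBS-oxy)propyl]-2,3-dihydro-1-benzofuran-2-yl]-2-methoxyphenyl allyl ether F5. The acid (2E)-3-[4-(prop-2-en-1-yloxy)phenyl]prop-2-enoic acid F6 is made from commercial 4-(prop-2-en-1-yloxy)benzaldehyde and malonic acid (pyridine, catalytic piperidine, 90 °C; Knoevenagel–Doebner condensation). Steglich esterification (dicyclohexylcarbodiimide, 4-(dimethylamino)pyridine, CH2Cl2) of F5 with F6 should give the bis-allyl ester {(2R,3S)-2-[3-methoxy-4-(prop-2-en-1-yloxy)phenyl]-7-methoxy-5-[3-(TBS-oxy)propyl]-2,3-dihydro-1-benzofuran-3-yl}methyl (2E)-3-[4-(prop-2-en-1-yloxy)phenyl]prop-2-enoate F7. Pd(PPh3)4 (zerovalent palladium) with morpholine in THF should then remove both allyl groups to give 21, where the route is rejoined before step 12.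

**Further compounds**

F1 | step 10 | 4-[(2S)-3-hydroxy-1-methoxy-2-{2-(TBS-oxy)-3-methoxy-5-[3-(TBS-oxy)propyl]phenyl}propyl]-2-methoxyphenol (both C1 epimers) | COc1cc(C(OC)[C@H](CO)c2cc(CCCO[Si](C)(C)C(C)(C)C)cc(OC)c2O[Si](C)(C)C(C)(C)C)ccc1O
F2 | step 10 | 2-[(2S)-3-hydroxy-1-(4-hydroxy-3-methoxyphenyl)-1-methoxypropan-2-yl]-6-methoxy-4-[3-(TBS-oxy)propyl]phenol (both C1 epimers) | COc1cc(C(OC)[C@H](CO)c2cc(CCCO[Si](C)(C)C(C)(C)C)cc(OC)c2O)ccc1O
F3 | step 7 | (2E)-3-[4-(benzyloxy)-3-methoxyphenyl]-2-{2-(TBS-oxy)-3-methoxy-5-[3-(TBS-oxy)propyl]phenyl}prop-2-enoic acid | COc1cc(/C=C(/C(=O)O)c2cc(CCCO[Si](C)(C)C(C)(C)C)cc(OC)c2O[Si](C)(C)C(C)(C)C)ccc1OCc1ccccc1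
F4 | step 7 | (2S)-3-[4-(benzyloxy)-3-methoxyphenyl]-2-{2-(TBS-oxy)-3-methoxy-5-[3-(TBS-oxy)propyl]phenyl}propanoic acid | COc1cc(C[C@H](C(=O)O)c2cc(CCCO[Si](C)(C)C(C)(C)C)cc(OC)c2O[Si](C)(C)C(C)(C)C)ccc1OCc1ccccc1
F5 | step 11 | {(2R,3S)-7-methoxy-2-[3-methoxy-4-(prop-2-en-1-yloxy)phenyl]-5-[3-(TBS-oxy)propyl]-2,3-dihydro-1-benzofuran-3-yl}methanol | COc1cc([C@@H]2Oc3c(OC)cc(CCCO[Si](C)(C)C(C)(C)C)cc3[C@H]2CO)ccc1OCC=C
F6 | step 11 | (2E)-3-[4-(prop-2-en-1-yloxy)phenyl]prop-2-enoic acid | OC(=O)/C=C/c1ccc(OCC=C)cc1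
F7 | step 11 | {(2R,3S)-7-methoxy-2-[3-methoxy-4-(prop-2-en-1-yloxy)phenyl]-5-[3-(TBS-oxy)propyl]-2,3-dihydro-1-benzofuran-3-yl}methyl (2E)-3-[4-(prop-2-en-1-yloxy)phenyl]prop-2-enoate | COc1cc([C@@H]2Oc3c(OC)cc(CCCO[Si](C)(C)C(C)(C)C)cc3[C@H]2COC(=O)/C=C/c2ccc(OCC=C)cc2)ccc1OCC=C
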